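The data were computed from invented constants.

How much of the free monomer in this flask has reacted by 5.0 h, and how long are its chains on average?

| setting | Thursday's | Tuesday's | Sunday's | flask |
|---|---|---|---|---|
| free monomer | 0.60 M | 0.60 M | 1.2 M | 0.60 M |
| pre-initiator | 0.36 mol% | 0.81 mol% | 0.54 mol% | 0.54 mol% |
| remark | run made earlier | run made earlier | run made earlier |  |
| time |  |  |  | 5.0 h |

- Thursday's (time / h: monomer in chains / %, free monomer / %): 0.200: 0, 99.4; 0.667: 1.8, 98.5; 1.00: 5.2, 94.6; 1.50: 11.4, 89.4; 2.50: 28.2, 71.7; 3.00: 34.1, 64.0
- Tuesday's (time / h: monomer in chains / %, free monomer / %): 0.500: 1.9, 97.7; 1.00: 11.4, 89.6; 1.50: 22.9, 77.6; 2.00: 36.3, 63.5; 2.50: 49.4, 50.8; 3.00: 60.2, 40.4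
- Sunday's (time / h: monomer in chains / %, free monomer / %): 0.250: 1.0, 99.8; 0.417: 3.3, 96.4; 0.833: 12.4, 88.4; 1.50: 32.7, 67.2; 3.00: 74.7, 25.3

(scatter of a reading: 0.5 percentage points)

- the average divides the monomer in chains by the number of chains begun, living and dead together
- the numbers in the tables scatter by 0.5 percentage points (one standard deviation)
- steps thought possible: monomer in chains + living end -> free monomer + living end; free monomer + initiator -> living end + monomer in chains; free monomer + living end -> monomer in chains + living end; pre-initiator -> initiator
- the earlier runs do not show the number of chains; that part of a forecast is a guess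

- average number of monomer units in a chain (chains begun, living or dead) at 5.0 h
- part of the free monomer that has reacted at 5.0 h

The earlier runs start slowly (an induction period), and two chemists begin from the same reading of them. Across these runs, ln(c(free monomer charged)/c(free monomer)) grows roughly with the square of the time and with c(pre-initiator charged). So they give a flask a clock, the time at which that logarithm reaches 1 on this square law, and on the same reading the clock goes as one over the square root of c(pre-initiator charged). Tuesday's 63.5% at 2.00 h gives a clock of 2.97 h, and the smaller charge here stretches it to 3.63 h, the flask's clock.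

The first chemist trusts this clock to the end. At 5.0 h it leaves 15.1% free monomer, so 84.9% has reacted.

The second chemist objects. On its own clock, Tuesday's run should hold 36.0% at 3.00 h, but it reads 40.4%, a gap of 4.4 percentage points, larger than the scatter of 0.5 points. So the clock bends late. The forecast takes this side: “I take ≈ 1.5, so c is about 78%”. It gives 78% and 250 units per chain, the second being a guess, since the runs do not show the number of chains.

The flask gives 74.6% reacted, less than the clock's figure, and 245 units per chain, so the forecast stands.

    monomer in chains + living end → free monomer + living end, rate k1*[living end] as long as [monomer in chains] is above zero (k = 0.00960 s⁻¹)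
    free monomer + initiator → living end + monomer in chains (k = 0.00580 L mol⁻¹ s⁻¹)
    free monomer + living end → monomer in chains + living end, rate k3*[living end]*[free monomer] (k = 0.110 L mol⁻¹ s⁻¹)
    pre-initiator → initiator (k = 4.90 × 10⁻⁵ s⁻¹)

In this flask at 5.00 h monomer in chains is made 1.75 times as fast as it is used up, each step taken net, against 3.98 at 2.74 h. The first chemist's clock does hold for this flask up to 2.50 h: it gives 62.2% free monomer there, and the flask holds 62.6%. For the neighbour flask charged with 0.15 M free monomer, same loading of pre-initiator, the clock is 7.27 h and gives 62.3% at 5.00 h, while that flask holds 83.7%.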